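I decided to stop following the product and to follow what is neither solid nor product.

all flasks: free catalyst 19 mM
- north-west: solid substrate 0.15 M; temperature 15 °C; run made earlier
- west: solid substrate 1.9 M; temperature 26 °C; run made earlier
- noon: solid substrate 0.25 M; temperature 20 °C; time 40 h
- winter: solid substrate 0.12 M; temperature 20 °C; time 40 h
- summer: solid substrate 0.40 M; temperature 20 °C; time 40 h
- midnight: solid substrate 0.60 M; temperature 20 °C; time 40 h
- spring: solid substrate 1.5 M; temperature 20 °C; time 40 h
- dusk: solid substrate 0.20 M; temperature 20 °C; time 40 h

- north-west (time / h: product / %, solid substrate / %): 4.00: 7, 0; 10.0: 13, 0; 20.0: 19, 0; 30.0: 29, 1; 40.0: 30, 0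
- west (time / h: product / %, solid substrate / %): 3.00: 1, 87; 6.00: 4, 86; 12.0: 4, 86; 20.0: 5, 83; 40.0: 11, 77

(each reading ± 1.5 percentage points)

- a species is counted by the solid substrate in it: one spent catalyst counts as two
- given per volume of solution although it is solid: solid substrate
- the analysis behind the earlier runs scatters by 1.5 percentage points, standard deviation
- reactions considered so far: solid substrate <-> starting material; catalyst intermediate B -> free catalyst + product; free catalyst <-> dormant form; starting material + free catalyst -> catalyst intermediate A; 2 catalyst intermediate B -> spent catalyst; catalyst intermediate A <-> catalyst intermediate B
- at the start none of the solid substrate is in solution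
- what has only dissolved of solid substrate counts as not reacted

- the flasks put in order of amount of product, in percent of the solid substrate charged, best first, at 40 h (noon / winter / summer / midnight / spring / dusk)
- the same order at 8.0 h (noon / winter / summer / midnight / spring / dusk)
- the amount of product, in percent of the solid substrate charged of the flask you put first, at 40 h
- the amount of product, in percent of the solid substrate charged of the flask you put last, at 40 h

I set west beside spring, since both are charged far above what north-west dissolved. In west, solid fell by 10 percentage points between the first and last readings while product rose by 10 points. Dividing one rate by the other removes time and gives 1.00 of solid lost per product gained, within the scatter. Solid plus product therefore read 88.0% at 3.00 h and 88.0% at 40.0 h.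

The remainder, averaged over the readings and multiplied by the charge, is 0.213 M. This amount stands as neither solid nor product while solid lies in the flask, so it counts dissolved starting material together with what the catalyst holds, and I call it the solution ceiling. It is a reading at 26 °C, and carrying it to 20 °C was my own assumption.

Spring's charge is above the ceiling, so I expected solid to remain there as in west. Spring's share in neither form should then be 14.2% of the charge for as long as solid lies there. Midnight is also charged above the ceiling, with the same catalyst and temperature as spring, so I expected equal molar product from the two while both keep solid, and spring's percentage should be 0.400 of midnight's.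

The forecast gave winter > dusk > noon > summer > midnight > spring at 40 h and winter > dusk > noon > summer > midnight > spring at 8.0 h. It put the first flask at 40% (30% to 55%) and the last at 8% (5% to 12%), holding that above solubility “absolute product is about the same”.

The flasks gave winter > dusk > noon > summer > midnight > spring at 40 h and winter > dusk > noon > summer > midnight > spring at 8.0 h, with 49.9% in winter and 6.33% in spring. Both orders held and the low fell within its range, but the top stood 9.9 points above the forecast, whose figure is what a doubling rule from north-west gives.

    solid substrate ⇌ starting material, rate k1*(cs1 - [starting material]) while solid is left; crystals form when [starting material] > cs1 (solubility = 0.190 M, k = 1.06 h⁻¹)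
    catalyst intermediate B → free catalyst + product (k = 0.813 h⁻¹, Ea = 86.0 kJ mol⁻¹)
    free catalyst ⇌ dormant form (K = 9.40, k = 0.496 h⁻¹, Ea = 84.0 kJ mol⁻¹, ΔH = −57.0 kJ mol⁻¹)
    starting material + free catalyst → catalyst intermediate A (k = 9.86 M⁻¹ h⁻¹, Ea = 75.0 kJ mol⁻¹)
    2 catalyst intermediate B → spent catalyst (k = 6.04 M⁻¹ h⁻¹, Ea = 77.0 kJ mol⁻¹)
    catalyst intermediate A ⇌ catalyst intermediate B (K = 5.72, k = 4.40 h⁻¹, Ea = 97.0 kJ mol⁻¹, ΔH = −1.00 kJ mol⁻¹)
    (constants at 20 °C)

At 40.0 h in spring, starting material was made 1.00 times as fast as it was used up, each step taken net, and neither solid nor product stood at 13.1%, of it 12.5% starting material, against my 14.2%. Spring's product was 0.400 of midnight's, against my 0.400.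

For spring left until 6.0 d, with solid still present, the ceiling again gives 14.2% as neither solid nor product and the rest as solid plus product. The computed flask holds 69.7% solid and 17.0% product, which leaves 13.3% as neither, of it 12.6% starting material.

All runs were generated by integration for substances that don't exist, and the scatter is random.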